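**Plan**

- Numbering: C1 benzoyl bridgehead, C2/C4 ketones beside quaternary C3, C5 geranyl bridgehead, C9 bridging ketone, C6H2–C7H–C8Me2 bridge, C10H2, C11H, C12Me2, C13H(iPr), C14H2. Ring C1–C2–C3–C4–C5–C9 is a dearomatised phloroglucinol and C3 is also the spiro atom of cyclopentane C3–C11–C12–C13–C14, so an arene already bonded to C11 can close that ring by ipso attack of C3 on C14.
- Cuts, backwards: the transient C10–OH; C7–C10 together with C1–C8 (one Prins/cation–enol step); C1–benzoyl; C5–C6 (prenyl) and C5–geranyl; C3–C14; O–C10 (a temporary dihydrofuran tether that marks C2); aryl C3–C11 (aromatic Claisen); C12–C13 (Ireland–Claisen).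
- Forward ring order: arene (latent ring A) → dihydrofuran tether → cyclopentane with dearomatisation → tether opened → seven- and six-membered cage rings in one step.
- Stereochemistry: C13 and C11 by chirality transfer in two [3,3] shifts from CBS-derived carbinols; C3 from C11 through the cis ring fusion of the spirocyclisation; C5 by alkylation on the convex face; C1 and C7 by the geometry of the cage closure.

Key step: step 14

Remark: enolisable dione and triketone intermediates are drawn as single tautomers and the Prins product as its open hydroxy ketone; 3,5-bis(benzyloxy)phenol is taken as a purchasable O-protected phloroglucinol.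

**Step 1**
Reactants: 1 (3E)-5-methylhex-3-en-2-one
Product: 2 (2R,3E)-5-methylhex-3-en-2-ol
Conditions: (S)-2-methyl-CBS-oxazaborolidine (10 mol %), catecholborane, toluene, −78 °C
Reagents that add atoms: none
Why: Corey–Bakshi–Shibata reduction, in which the (S)-catalyst treats the alkenyl group as the large substituent and should deliver hydride to give the (R)-carbinol, catecholborane at low temperature keeping the reduction 1,2.

**Step 2**
Reactants: 2 (2R,3E)-5-methylhex-3-en-2-ol; 3 2-methylpropanoyl chloride
Product: 4 (2R,3E)-5-methylhex-3-en-2-yl 2-methylpropanoate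
Conditions: pyridine, DMAP (cat.), CH2Cl2, 0 °C → rt
Reagents that add atoms: none
Why: Routine acylation of a secondary alcohol by an acid chloride, which leaves the carbinol centre untouched.

**Step 3**
Reactants: 4 (2R,3E)-5-methylhex-3-en-2-yl 2-methylpropanoate
Product: 7 (3S,4E)-2,2-dimethyl-3-(propan-2-yl)hex-4-enoic acid, via trimethylsilyl ketene acetal 5 (not isolated), via trimethylsilyl ester 6 (not isolated)
Conditions: LiN(iPr)2, TMSCl, THF, −78 °C → 60 °C; 1 M HCl
Reagents that add atoms: chlorotrimethylsilane, C[Si](C)(C)Cl (silyl group present in 5 and 6 only, lost on work-up)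
Why: Ireland–Claisen rearrangement, in which the isobutyrate ketene acetal has no E/Z issue and the chair transition state with the carbinol methyl equatorial should transfer the (R)-carbinol chirality to C13, form the C12–C13 bond and give the E-propenyl group that later becomes C14.

**Step 4**
Reactants: 7 (3S,4E)-2,2-dimethyl-3-(propan-2-yl)hex-4-enoic acid
Product: 8 (3S,4E)-2,2-dimethyl-3-(propan-2-yl)hex-4-en-1-ol
Conditions: LiAlH4, Et2O, 0 °C → rt
Reagents that add atoms: none
Why: Hydride reduction of a hindered carboxylic acid to the neopentyl alcohol, with no stereocentre at risk.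

**Step 5**
Reactants: 8 (3S,4E)-2,2-dimethyl-3-(propan-2-yl)hex-4-en-1-ol
Product: 9 (3S,4E)-2,2-dimethyl-3-(propan-2-yl)hex-4-enal
Conditions: Dess–Martin periodinane, CH2Cl2, rt
Reagents that add atoms: none
Why: Dess–Martin oxidation to an α-quaternary aldehyde that can neither enolise nor epimerise.

**Step 6**
Reactants: 9 (3S,4E)-2,2-dimethyl-3-(propan-2-yl)hex-4-enal; 10 dimethyl (2-oxopropyl)phosphonate
Product: 11 (3E,6S,7E)-5,5-dimethyl-6-(propan-2-yl)nona-3,7-dien-2-one
Conditions: NaH, THF, 0 °C → rt
Reagents that add atoms: none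
Why: Horner–Wadsworth–Emmons olefination with a ketophosphonate anion, which should be reactive enough for the neopentyl aldehyde and E-selective.

**Step 7**
Reactants: 11 (3E,6S,7E)-5,5-dimethyl-6-(propan-2-yl)nona-3,7-dien-2-one
Product: 12 (2S,3E,6S,7E)-5,5-dimethyl-6-(propan-2-yl)nona-3,7-dien-2-ol
Conditions: (R)-2-methyl-CBS-oxazaborolidine (15 mol %), catecholborane, toluene, −78 °C
Reagents that add atoms: none
Why: Second Corey–Bakshi–Shibata reduction, now with the (R)-catalyst, which should set the (S)-carbinol under reagent control because C13 is remote.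

**Step 8**
Reactants: 12 (2S,3E,6S,7E)-5,5-dimethyl-6-(propan-2-yl)nona-3,7-dien-2-ol; 13 3,5-bis(benzyloxy)phenol
Product: 14 1,3-bis(benzyloxy)-5-{[(2R,3E,6S,7E)-5,5-dimethyl-6-(propan-2-yl)nona-3,7-dien-2-yl]oxy}benzene
Conditions: PPh3, DIAD, toluene, 0 °C → rt
Reagents that add atoms: none
Why: Mitsunobu etherification of a phenol, which should invert the carbinol to the (R)-ether, the SN2′ path being blocked by the quaternary carbon next to the alkene terminus.

**Step 9**
Reactants: 14 1,3-bis(benzyloxy)-5-{[(2R,3E,6S,7E)-5,5-dimethyl-6-(propan-2-yl)nona-3,7-dien-2-yl]oxy}benzene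
Product: 15 3,5-bis(benzyloxy)-2-[(2E,4R,6S,7E)-5,5-dimethyl-6-(propan-2-yl)nona-2,7-dien-4-yl]phenol
Conditions: europium tris(6,6,7,7,8,8,8-heptafluoro-2,2-dimethyl-3,5-octanedionate), Eu(fod)3 (10 mol %), CHCl3, 60 °C
Reagents that add atoms: none
Why: Lewis-acid-accelerated aromatic Claisen rearrangement through a chair transition state with the ether methyl equatorial, which should form the aryl C3–C11 bond ortho to oxygen, transfer the ether chirality suprafacially to C11 (R) and leave an E-propenyl group as the future C10.

**Step 10**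
Reactants: 15 3,5-bis(benzyloxy)-2-[(2E,4R,6S,7E)-5,5-dimethyl-6-(propan-2-yl)nona-2,7-dien-4-yl]phenol
Product: 17 (2R,4R)-2-[2,4-bis(benzyloxy)-6-hydroxyphenyl]-3,3-dimethyl-4-(propan-2-yl)pentane-1,5-diol, via bis-ozonide 16 (not isolated)
Conditions: O3, CH2Cl2, −78 °C (stopped at first blue colour); then NaBH4, MeOH, −78 → 0 °C
Reagents that add atoms: ozone, [O-][O+]=O
Why: Ozonolysis with borohydride work-up should cut both E-propenyl groups to C10H2OH and C14H2OH, the disubstituted alkenes reacting far faster than the arene at low temperature.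

**Step 11**
Reactants: 17 (2R,4R)-2-[2,4-bis(benzyloxy)-6-hydroxyphenyl]-3,3-dimethyl-4-(propan-2-yl)pentane-1,5-diol
Product: 18 (2R)-3-[(3R)-4,6-bis(benzyloxy)-2,3-dihydro-1-benzofuran-3-yl]-3-methyl-2-(propan-2-yl)butan-1-ol
Conditions: PPh3, DIAD, THF, 0 °C → rt
Reagents that add atoms: none
Why: Intramolecular Mitsunobu etherification, in which only C10–OH can reach the phenol oxygen in a 5-exo-tet closure, so the two primary alcohols are told apart and the O–C10 tether that marks C2 is installed.

**Step 12**
Reactants: 18 (2R)-3-[(3R)-4,6-bis(benzyloxy)-2,3-dihydro-1-benzofuran-3-yl]-3-methyl-2-(propan-2-yl)butan-1-ol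
Product: 19 (3R)-4,6-bis(benzyloxy)-3-[(3R)-3-(bromomethyl)-2,4-dimethylpentan-2-yl]-2,3-dihydro-1-benzofuran
Conditions: CBr4, PPh3, CH2Cl2, 0 → 40 °C
Reagents that add atoms: carbon tetrabromide, BrC(Br)(Br)Br
Why: Appel bromination of the remaining primary alcohol by bromide attack on the alkoxyphosphonium salt, warmed because C14 is β-branched.

**Step 13**
Reactants: 19 (3R)-4,6-bis(benzyloxy)-3-[(3R)-3-(bromomethyl)-2,4-dimethylpentan-2-yl]-2,3-dihydro-1-benzofuran
Product: 20 (3R)-3-[(3R)-3-(bromomethyl)-2,4-dimethylpentan-2-yl]-2,3-dihydro-1-benzofuran-4,6-diol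
Conditions: H2 (1 atm), 10% Pd/C, EtOAc, rt
Reagents that add atoms: none
Why: Neutral hydrogenolysis of the two benzyl ethers, which should spare the hindered primary alkyl bromide and the alkyl aryl ether and give the C3-substituted phloroglucinol whose C2 oxygen is tied to C10.

**Step 14**
Reactants: 20 (3R)-3-[(3R)-3-(bromomethyl)-2,4-dimethylpentan-2-yl]-2,3-dihydro-1-benzofuran-4,6-diol
Product: 21 cyclic enol ether of the spiro trione (C3 spiro centre; cyclopentane C3–C11–C12–C13–C14; dihydrofuran C2–O–C10H2–C11; ring A C2=C1H–C9(=O)–C5H2–C4(=O); 3R,11R,13R)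
Conditions: LiOtBu (2.05 equiv), tBuOH, 70 °C, 0.01 M; aq. NaH2PO4
Reagents that add atoms: none
Why: Two equivalents of LiOtBu turn 20 into its resorcinolate dianion, whose charge is shared by ring carbon C3, and this already substituted carbon displaces bromide from C14 in an ipso attack, the loss of aromaticity being paid for by the stable 1,3-dione anion of 21, which cannot rearomatise because C3 is quaternary. The closest known reactions are the Winstein–Baird Ar1-5 phenoxide cyclisations of 4-arylbutyl sulfonates to spiro[4.5]dienones and the geminal C-alkylation of phloroglucinols. The cyclopentane C3–C11–C12–C13–C14 closes in a 5-exo-tet mode, helped by the gem-dimethyl group on C12. The new stereocentre C3 is controlled by C11, because the four-atom tether can reach C3 only from the face of the dihydrobenzofuran that carries C12 (cis ring fusion), and since the oxygen tied to C10 marks C2 this single outcome is the target configuration. C- over O-alkylation is secured by ring size (five-membered C-closure against a seven-membered aryl ether through the C4 oxygen), by the tight lithium ion pair in tert-butanol, and by using no excess alkoxide, so that E2 loss of HBr from the β-branched bromide is not provoked.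

**Step 15**
Reactants: 21 cyclic enol ether of the spiro trione; 22 geranyl bromide
Product: 23 C5-geranyl derivative of 21 (C5–H epimers and enol equilibrate)
Conditions: NaOMe (1.1 equiv), MeOH, 0 °C → rt
Reagents that add atoms: none
Why: C-alkylation of a cyclic 1,3-dione anion by an allylic bromide in a protic medium, as in the C-prenylation of acylphloroglucinols, with C5 the only doubly activated carbon because C2 is locked as the enol ether, and with geranyl introduced first so that it ends on the concave face after step 16.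

**Step 16**
Reactants: 23 C5-geranyl derivative of 21; 24 prenyl bromide
Product: 25 C5-geranyl C5-prenyl derivative of 21 (prenyl on the ring-A face of C11, geranyl on the face of C14)
Conditions: NaH, toluene–THF, 0 °C → rt
Reagents that add atoms: none
Why: Second C-alkylation of the sodium enolate in a weakly polar medium, in which prenyl bromide should approach C5 on the convex face, anti to the pseudo-axial C14 of the cyclopentane held under ring A by the dihydrofuran tether, so that the C6 carbon comes to lie syn to C11 as the cage requires.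

**Step 17**
Reactants: 25 C5-geranyl C5-prenyl derivative of 21; 26 benzoyl chloride
Product: 27 C1-benzoyl derivative of 25
Conditions: lithium 2,2,6,6-tetramethylpiperidide, THF, −78 °C; then 26, −78 → −40 °C
Reagents that add atoms: none
Why: α-Lithiation of the vinylogous ester at the vinylic C1–H, the only acidic site once C3 and C5 are quaternary, followed by C-acylation, as practised on the vinylogous esters of bicyclic acylphloroglucinol cores.

**Step 18**
Reactants: 27 C1-benzoyl derivative of 25
Product: 28 hydroxy triketone (C10H2OH on C11; enolised C1-benzoyl C2/C9 dione; C4 ketone; C5 as in 25)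
Conditions: LiOH, 1,4-dioxane–H2O, 70 °C; 1 M HCl to pH 3
Reagents that add atoms: lithium hydroxide, [Li+].[OH-]
Why: Hydroxide addition–elimination at C2 of the acyl-activated vinylogous ester should release C10–OH and the delocalised triketonate, whose charge shields the benzoyl and ring carbonyls from retro-Claisen cleavage.

**Step 19**
Reactants: 28 hydroxy triketone
Product: 29 aldehyde (C10HO on C11; otherwise as 28)
Conditions: Dess–Martin periodinane, CH2Cl2, 0 °C → rt
Reagents that add atoms: none
Why: Dess–Martin oxidation of the primary alcohol, for which ligand exchange at iodine should outrun attack by the hydrogen-bonded, electron-poor enol, while C11, flanked by two quaternary carbons, should not epimerise.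

**Step 20**
Reactants: 29 aldehyde
Product: 30 10-hydroxy derivative of the target (C10 configuration not assigned)
Conditions: Sc(OTf)3 (10 mol %), 2,6-di-tert-butylpyridine (20 mol %), 4 Å MS, CH2Cl2, −20 °C → rt
Reagents that add atoms: none
Why: Proposed new method: the scandium-activated C10 aldehyde should be attacked by C7 of the C5 prenyl group on the same face (Prins addition closing the seven-membered ring C10–C7–C6–C5–C4–C3–C11), and the tertiary C8 cation should then be captured by the benzoyl-bearing enol carbon C1 in a six-membered closure that completes the bicyclo[3.3.1]nonane and with it the homoadamantane; C7 and C1 are fixed by the cage, an unproductive alkene orientation being able to revert by retro-Prins fragmentation, and the hindered pyridine removes stray acid that would protonate the geranyl chain. The closest known reaction types are Lewis-acid Prins and carbonyl–ene cyclisations of aldehydes onto trisubstituted alkenes and the biomimetic cation–enol cyclisation of lavandulyl-substituted dearomatised acylphloroglucinols.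

**Step 21**
Reactants: 30 10-hydroxy derivative of the target
Product: 31 O-phenyl thionocarbonate of 30 at C10
Conditions: PhOC(S)Cl, pyridine, DMAP, CH2Cl2, rt
Reagents that add atoms: O-phenyl chlorothionoformate, S=C(Cl)Oc1ccccc1
Why: Thioacylation of the secondary alcohol under amine catalysis, which avoids an alkoxide that could open the non-enolisable cage diketones by retro-Claisen attack.

**Step 22**
Reactants: 31 O-phenyl thionocarbonate of 30
Product: 32 CNP0155129.1
Conditions: Bu3SnH, AIBN, toluene, 90 °C
Reagents that add atoms: none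
Why: Barton–McCombie deoxygenation, in which the secondary C10 radical is not positioned for acyl migration (no carbonyl carbon two atoms away) and is too remote from the trisubstituted alkenes to cyclise before hydrogen transfer from tin.

**Compound list**

1 | (3E)-5-methylhex-3-en-2-one | CC(=O)/C=C/C(C)C | starting material
2 | (2R,3E)-5-methylhex-3-en-2-ol | C[C@@H](O)/C=C/C(C)C | intermediate
3 | 2-methylpropanoyl chloride (isobutyryl chloride) | CC(C)C(Cl)=O | starting material
4 | (2R,3E)-5-methylhex-3-en-2-yl 2-methylpropanoate | C[C@@H](OC(=O)C(C)C)/C=C/C(C)C | intermediate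
5 | trimethylsilyl ketene acetal of 4 | C[C@@H](OC(O[Si](C)(C)C)=C(C)C)/C=C/C(C)C | intermediate
6 | trimethylsilyl (3S,4E)-2,2-dimethyl-3-(propan-2-yl)hex-4-enoate | C[Si](C)(C)OC(=O)C(C)(C)[C@@H](C(C)C)/C=C/C | intermediate
7 | (3S,4E)-2,2-dimethyl-3-(propan-2-yl)hex-4-enoic acid | OC(=O)C(C)(C)[C@@H](C(C)C)/C=C/C | intermediate
8 | (3S,4E)-2,2-dimethyl-3-(propan-2-yl)hex-4-en-1-ol | OCC(C)(C)[C@@H](C(C)C)/C=C/C | intermediate
9 | (3S,4E)-2,2-dimethyl-3-(propan-2-yl)hex-4-enal | O=CC(C)(C)[C@@H](C(C)C)/C=C/C | intermediate
10 | dimethyl (2-oxopropyl)phosphonate | COP(=O)(CC(C)=O)OC | starting material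
11 | (3E,6S,7E)-5,5-dimethyl-6-(propan-2-yl)nona-3,7-dien-2-one | CC(=O)/C=C/C(C)(C)[C@@H](C(C)C)/C=C/C | intermediate
12 | (2S,3E,6S,7E)-5,5-dimethyl-6-(propan-2-yl)nona-3,7-dien-2-ol | C[C@H](O)/C=C/C(C)(C)[C@@H](C(C)C)/C=C/C | intermediate
13 | 3,5-bis(benzyloxy)phenol | Oc1cc(OCc2ccccc2)cc(OCc2ccccc2)c1 | starting material
14 | 1,3-bis(benzyloxy)-5-{[(2R,3E,6S,7E)-5,5-dimethyl-6-(propan-2-yl)nona-3,7-dien-2-yl]oxy}benzene | C[C@@H](Oc1cc(OCc2ccccc2)cc(OCc2ccccc2)c1)/C=C/C(C)(C)[C@@H](C(C)C)/C=C/C | intermediate
15 | 3,5-bis(benzyloxy)-2-[(2E,4R,6S,7E)-5,5-dimethyl-6-(propan-2-yl)nona-2,7-dien-4-yl]phenol | C/C=C/[C@@H](c1c(O)cc(OCc2ccccc2)cc1OCc1ccccc1)C(C)(C)[C@@H](C(C)C)/C=C/C | intermediate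
16 | bis(1,2,4-trioxolane) of 15 (both propenyl groups as ozonides, trioxolane carbons as mixtures) | CC1OOC(O1)[C@@H](c1c(O)cc(OCc2ccccc2)cc1OCc1ccccc1)C(C)(C)[C@@H](C(C)C)C1OOC(C)O1 | intermediate
17 | (2R,4R)-2-[2,4-bis(benzyloxy)-6-hydroxyphenyl]-3,3-dimethyl-4-(propan-2-yl)pentane-1,5-diol | OC[C@@H](c1c(O)cc(OCc2ccccc2)cc1OCc1ccccc1)C(C)(C)[C@@H](C(C)C)CO | intermediate
18 | (2R)-3-[(3R)-4,6-bis(benzyloxy)-2,3-dihydro-1-benzofuran-3-yl]-3-methyl-2-(propan-2-yl)butan-1-ol | OC[C@H](C(C)C)C(C)(C)[C@H]1COc2cc(OCc3ccccc3)cc(OCc3ccccc3)c12 | intermediate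
19 | (3R)-4,6-bis(benzyloxy)-3-[(3R)-3-(bromomethyl)-2,4-dimethylpentan-2-yl]-2,3-dihydro-1-benzofuran | BrC[C@H](C(C)C)C(C)(C)[C@H]1COc2cc(OCc3ccccc3)cc(OCc3ccccc3)c12 | intermediate
20 | (3R)-3-[(3R)-3-(bromomethyl)-2,4-dimethylpentan-2-yl]-2,3-dihydro-1-benzofuran-4,6-diol | BrC[C@H](C(C)C)C(C)(C)[C@H]1COc2cc(O)cc(O)c12 | intermediate
21 | cyclic enol ether of the spiro trione (C3 spiro; cyclopentane C3–C11–C12–C13–C14; dihydrofuran C2–O–C10H2–C11; C2=C1H–C9(=O)–C5H2–C4(=O); 3R,11R,13R) | C1C(=O)C=C2OC[C@@H]3C(C)(C)[C@@H](C(C)C)C[C@]23C1=O | intermediate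
22 | geranyl bromide, (2E)-1-bromo-3,7-dimethylocta-2,6-diene | CC(C)=CCC/C(C)=C/CBr | starting material
23 | C5-geranyl derivative of 21 (C5 unassigned, enolisable) | CC(C)=CCC/C(C)=C/CC1C(=O)C=C2OC[C@@H]3C(C)(C)[C@@H](C(C)C)C[C@]23C1=O | intermediate
24 | prenyl bromide, 1-bromo-3-methylbut-2-ene | CC(C)=CCBr | starting material
25 | C5-geranyl C5-prenyl derivative of 21 (prenyl syn to C11, geranyl syn to C14) | CC(C)=CCC/C(C)=C/C[C@]1(CC=C(C)C)C(=O)C=C2OC[C@@H]3C(C)(C)[C@@H](C(C)C)C[C@]23C1=O | intermediate
26 | benzoyl chloride | O=C(Cl)c1ccccc1 | starting material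
27 | C1-benzoyl derivative of 25 | CC(C)=CCC/C(C)=C/C[C@]1(CC=C(C)C)C(=O)C(C(=O)c4ccccc4)=C2OC[C@@H]3C(C)(C)[C@@H](C(C)C)C[C@]23C1=O | intermediate
28 | hydroxy triketone (C10H2OH; enolised C1-benzoyl C2/C9 dione; C4 ketone) | CC(C)=CCC/C(C)=C/C[C@]1(CC=C(C)C)C(=O)C(C(=O)c2ccccc2)=C(O)[C@]2(C[C@H](C(C)C)C(C)(C)[C@H]2CO)C1=O | intermediate
29 | aldehyde (C10HO; otherwise as 28) | CC(C)=CCC/C(C)=C/C[C@]1(CC=C(C)C)C(=O)C(C(=O)c2ccccc2)=C(O)[C@]2(C[C@H](C(C)C)C(C)(C)[C@H]2C=O)C1=O | intermediate
30 | 10-hydroxy derivative of the target (C10 unassigned) | CC(C)=CCC/C(C)=C/C[C@@]12C[C@H]3C(O)[C@@H]4C(C)(C)[C@@H](C(C)C)C[C@]4(C1=O)C(=O)[C@@](C(=O)c1ccccc1)(C2=O)C3(C)C | intermediate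
31 | O-phenyl thionocarbonate of 30 | CC(C)=CCC/C(C)=C/C[C@@]12C[C@H]3C(OC(=S)Oc5ccccc5)[C@@H]4C(C)(C)[C@@H](C(C)C)C[C@]4(C1=O)C(=O)[C@@](C(=O)c1ccccc1)(C2=O)C3(C)C | intermediate
32 | CNP0155129.1 | CC(C)=CCC/C(C)=C/C[C@@]12C[C@H]3C[C@@H]4C(C)(C)[C@@H](C(C)C)C[C@]4(C1=O)C(=O)[C@@](C(=O)c1ccccc1)(C2=O)C3(C)C | target

**Totals and risks**

Total step count: 22. Longest linear sequence: 22 steps (1 → 32).

Steps most likely to fail:

1. Step 20 (Proposed new method). The cascade may stop after the first bond by proton loss to an isopropenyl group, the aldehyde may be held back as its lactol with the C2 enol, or stray acid may protonate the geranyl chain before the cage closes. The fallback sets out from 29 and returns to 30 by two known steps. Me2AlCl (2.2 equiv, CH2Cl2, −78 °C), a proton-scavenging Lewis acid, should bring about a concerted intramolecular carbonyl–ene reaction between the C10 aldehyde and the C5 prenyl group to give the seven-membered homoallylic alcohol with a C7 isopropenyl group F1. Catalytic TsOH·H2O in CH2Cl2 would then protonate the isopropenyl group of F1 so that the C8 cation is captured by C1, the established cation–enol closure of lavandulyl-type side chains on dearomatised acylphloroglucinols, arriving at 30.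

2. Step 16. The prenyl bromide may fail to distinguish the two faces of the C5 enolate, or oxygen alkylation may compete. The fallback goes from 23 directly to 25 and isolates no new compound (F0). It is a Tsuji–Trost prenylation with tert-butyl (3-methylbut-2-en-1-yl) carbonate, Pd2(dba)3 and a chiral Trost bisphosphine ligand, both antipodes to be screened. The stabilised enolate should attack the unsubstituted allyl terminus from outside the metal at carbon, and the ligand rather than the substrate would select the enolate face.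

3. Step 9. The [3,3] shift must bond the arene to a carbon next to quaternary C12; if it is slow, ionisation of the electron-rich allyl aryl ether to an ion pair may erode the chirality transfer or deliver the arene to the methyl-bearing terminus. The fallback sets out from 12 and 13 and returns at 15. Phenol 13 is protected (MOMCl, iPr2NEt) as 1,3-bis(benzyloxy)-5-(methoxymethoxy)benzene F2, and 12 is esterified (picolinic acid, DCC, DMAP) to its pyridine-2-carboxylate ester F3. F2 is lithiated between the OMOM and OBn groups (nBuLi, THF, 0 °C), transmetallated (MgBr2·OEt2, then CuBr·SMe2) and added to F3. The chelating picolinate should direct a copper-mediated anti-SN2′ arylation with 1,3-chirality transfer from the (S)-carbinol to C11, the same stereochemical sense as inversion followed by the suprafacial Claisen shift, giving the MOM ether of 15 F4. HCl in methanol would then remove the MOM group and give 15.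

**Further compounds**

F1 | step 20 | seven-membered carbonyl–ene adduct (C10 carbinol unassigned; C7 isopropenyl; enolised C1-benzoyl triketone) | CC(C)=CCC/C(C)=C/C[C@@]12C[C@H](C(C)=C)C(O)[C@@H]3C(C)(C)[C@@H](C(C)C)C[C@]3(C1=O)C(O)=C(C(=O)c1ccccc1)C2=O
F0 | step 16 | none | none
F2 | step 9 | 1,3-bis(benzyloxy)-5-(methoxymethoxy)benzene | COCOc1cc(OCc2ccccc2)cc(OCc2ccccc2)c1
F3 | step 9 | (2S,3E,6S,7E)-5,5-dimethyl-6-(propan-2-yl)nona-3,7-dien-2-yl pyridine-2-carboxylate | C[C@H](OC(=O)c1ccccn1)/C=C/C(C)(C)[C@@H](C(C)C)/C=C/C
F4 | step 9 | 1,5-bis(benzyloxy)-2-[(2E,4R,6S,7E)-5,5-dimethyl-6-(propan-2-yl)nona-2,7-dien-4-yl]-3-(methoxymethoxy)benzene (MOM ether of 15) | C/C=C/[C@@H](c1c(OCOC)cc(OCc2ccccc2)cc1OCc1ccccc1)C(C)(C)[C@@H](C(C)C)/C=C/C
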